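**Strategy.** Ring A is the epoxycyclohexane (C1 bears the CH2 linker, C2 the isopropenyl group, C3 and C4 are the epoxide CH and C–CH3 carbons); ring B is the bromohydrin ring. Ring A is cut at C1–C2 and C3–C4. The key step exploits the trisubstituted epoxide flanked by C1: C1 and C3 become the two carbons of an alkenylsulfonium salt that already carries ring B, while C2, C5, C6 and C4 come from an acyclic triketone. In one operation the diketonate adds to C1 and the resulting sulfur ylide closes onto the C4 ketone, forming ring A and the epoxide; a chiral sulfide controls the configuration, and the retained acetyl group later becomes the isopropenyl group.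

Key step: step 10

Assumption: (1R,4R,5R)-isothiocineole is taken to give the ring A configuration drawn; if the ylide shows the opposite facial preference, the enantiomeric sulfide is used in step 8 and nothing else changes.

Step 1
Reactants: 1 (1S,2S,4R)-limonene-1,2-diol
Product: 3 cyclic sulfate of (1S,2S,4R)-4-acetyl-1-methylcyclohexane-1,2-diol, via cyclic sulfite 2 (not isolated)
Conditions: SOCl2, Et3N, CH2Cl2, 0 °C; then RuCl3·3H2O (cat.), NaIO4, MeCN/CCl4/H2O, 0 °C to rt
Reagents that add atoms: thionyl chloride O=S(Cl)Cl; sodium periodate [Na+].[O-]I(=O)(=O)=O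
Why: Thionyl chloride closes the trans-diol (through its diequatorial chair) to the cyclic sulfite, and RuO4 generated in the flask then oxidises sulfur to the cyclic sulfate and cleaves the isopropenyl alkene to the methyl ketone (cyclic sulfate formation combined with oxidative alkene cleavage), with no stereocentre touched.

Step 2
Reactants: 3 cyclic sulfate of (1S,2S,4R)-4-acetyl-1-methylcyclohexane-1,2-diol
Product: 5 1-[(1R,3R,4S)-3-bromo-4-hydroxy-4-methylcyclohexyl]ethan-1-one, via lithium alkyl sulfate 4 (not isolated)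
Conditions: LiBr, THF, 40 °C; then H2SO4 (cat.), H2O, THF, rt
Reagents that add atoms: lithium bromide [Li+].[Br-]
Why: Bromide opens the cyclic sulfate by SN2 at the secondary carbon with inversion, which places bromine cis to the tertiary oxygen, and acid-catalysed hydrolysis of the tertiary alkyl sulfate goes by S–O cleavage with retention (cyclic sulfate ring opening).

Step 3
Reactants: 5 1-[(1R,3R,4S)-3-bromo-4-hydroxy-4-methylcyclohexyl]ethan-1-one
Product: 6 1-[(1R,3R,4S)-3-bromo-4-methyl-4-(triethylsilyloxy)cyclohexyl]ethan-1-one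
Conditions: Et3SiOTf, 2,6-lutidine, CH2Cl2, −78 to 0 °C
Reagents that add atoms: triethylsilyl trifluoromethanesulfonate CC[Si](CC)(CC)OS(=O)(=O)C(F)(F)F
Why: The silyl triflate with a hindered base silylates the tertiary alcohol (silyl ether protection), so that the later basic and electrophilic steps cannot act on the cis-bromohydrin.

Step 4
Reactants: 6 1-[(1R,3R,4S)-3-bromo-4-methyl-4-(triethylsilyloxy)cyclohexyl]ethan-1-one
Product: 7 1-[(1R,3R,4S)-3-bromo-4-methyl-4-(triethylsilyloxy)cyclohexyl]ethenyl trifluoromethanesulfonate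
Conditions: KHMDS, THF, −78 °C; then PhNTf2, −78 to 0 °C
Reagents that add atoms: N-phenylbis(trifluoromethanesulfonimide) O=S(=O)(N(c1ccccc1)S(=O)(=O)C(F)(F)F)C(F)(F)F
Why: Kinetic deprotonation of the methyl ketone on the methyl side and O-sulfonylation of the enolate give the 1,1-disubstituted alkenyl triflate (enol triflate formation) without epimerising the ring carbon, which is already in its equatorial configuration.

Step 5
Reactants: 7 alkenyl triflate; 8 (3-ethoxy-3-oxopropyl)zinc bromide
Product: 9 ethyl 4-[(1R,3R,4S)-3-bromo-4-methyl-4-(triethylsilyloxy)cyclohexyl]pent-4-enoate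
Conditions: Pd(PPh3)4 (cat.), THF, 50 °C
Reagents that add atoms: none
Why: Negishi coupling joins the alkenyl triflate to the primary alkylzinc homoenolate and leaves the unactivated secondary bromide alone, because the alkenyl triflate undergoes oxidative addition far faster.

Step 6
Reactants: 9 ethyl 4-[(1R,3R,4S)-3-bromo-4-methyl-4-(triethylsilyloxy)cyclohexyl]pent-4-enoate
Product: 10 4-[(1R,3R,4S)-3-bromo-4-methyl-4-(triethylsilyloxy)cyclohexyl]pent-4-enal
Conditions: DIBAL-H, CH2Cl2, −78 °C
Reagents that add atoms: none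
Why: Partial reduction of the ester at low temperature stops at the aluminium hemiacetal, which gives the aldehyde on work-up (DIBAL-H ester to aldehyde reduction).

Step 7
Reactants: 10 4-[(1R,3R,4S)-3-bromo-4-methyl-4-(triethylsilyloxy)cyclohexyl]pent-4-enal
Product: 12 2-chloro-4-[(1R,3R,4S)-3-bromo-4-methyl-4-(triethylsilyloxy)cyclohexyl]pent-4-en-1-ol, via alpha-chloro aldehyde 11 (not isolated)
Conditions: NCS, DL-proline (cat.), CH2Cl2, 0 °C; then NaBH4, MeOH, 0 °C
Reagents that add atoms: N-chlorosuccinimide O=C1CCC(=O)N1Cl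
Why: Enamine-catalysed alpha-chlorination of the aldehyde followed by borohydride reduction gives the 2-chloro alcohol; the C–Cl centre forms as both epimers, which is harmless because it is destroyed by elimination in step 10.

Step 8
Reactants: 12 2-chloro alcohol; 13 (1R,4R,5R)-isothiocineole
Product: 15 S-(2-chloroalkyl)isothiocineolium triflate, via primary triflate 14 (not isolated)
Conditions: Tf2O, 2,6-lutidine, CH2Cl2, −78 °C; then 13, −78 °C to rt
Reagents that add atoms: trifluoromethanesulfonic anhydride O=S(=O)(OS(=O)(=O)C(F)(F)F)C(F)(F)F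
Why: The primary triflate alkylates the sulfide by SN2 on its exposed exo lone pair (sulfonium salt formation), which should give a single configuration at sulfur.

Step 9
Reactants: 16 pentane-2,4-dione; 17 but-3-en-2-one
Product: 18 3-acetylheptane-2,6-dione
Conditions: FeCl3·6H2O (cat.), neat, rt
Reagents that add atoms: none
Why: Lewis-acid-catalysed Michael addition of the 1,3-diketone to the enone gives the mono-adduct without the aldol side reactions of base catalysis.

Step 10
Reactants: 15 S-(2-chloroalkyl)isothiocineolium triflate; 18 3-acetylheptane-2,6-dione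
Product: 21 ring A epoxide bearing two acetyl groups on C2, via alkenylsulfonium triflate 19 (not isolated), via sulfonium ylide 20 (not isolated)
Conditions: DBU (2.2 equiv), CH2Cl2, 0 °C to rt
Reagents that add atoms: none
Why: DBU eliminates HCl from 15 to give the alkenylsulfonium salt 19, the diketonate of 18 adds to its beta carbon (C1), the resulting ylide carbon (C3) attacks the side-chain ketone (C4) and the alkoxide then displaces isothiocineole to close the epoxide. This is the conjugate addition/intramolecular Corey–Chaykovsky epoxy-annulation of alkenylsulfonium salts with ketone-tethered carbon nucleophiles, run here with a chiral sulfide. Ring A closes 6-exo-trig (attack on an acetyl carbonyl would need a four-membered ring) and the epoxide closes 3-exo-tet. C3 should be set by the isothiocineole scaffold, which exposes one face of the ylide; C4 follows from the anti-periplanar displacement, which enforces the cis ring fusion; C1 should be set because addition of the stabilised diketonate is reversible and the chair-like closure runs through the epimer with the C1 side chain equatorial and trans to the bulky sulfonio group (the axial acetyl on C2 disfavours an axial sulfonio group), so that inversion at C3 leaves the epoxide oxygen cis to that side chain; C2 carries two acetyl groups and is not yet stereogenic. The step needs C-alkylation of the diketonate and ring closure faster than ylide decomposition, which the soft tertiary carbanion, the absence of acidic hydrogen on C2 and the six-membered transition state should secure.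

Step 11
Reactants: 21 ring A epoxide bearing two acetyl groups on C2
Product: 22 ring A epoxide bearing one acetyl group on C2 (C2 S)
Conditions: K2CO3, MeOH, rt
Reagents that add atoms: none
Why: Methoxide-mediated retro-Claisen cleavage of the non-enolisable 1,3-diketone removes one acetyl group as methyl acetate, and the enolate is protonated and equilibrated to the C2 epimer with the acetyl group equatorial and trans to the C1 side chain (thermodynamic control).

Step 12
Reactants: 22 ring A epoxide bearing one acetyl group on C2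
Product: 23 triethylsilyl ether of the target
Conditions: Ph3PCH3Br, KOtBu, THF, 0 °C to rt
Reagents that add atoms: methyltriphenylphosphonium bromide C[P+](c1ccccc1)(c1ccccc1)c1ccccc1.[Br-]
Why: Wittig methylenation turns the C2 acetyl group into the isopropenyl group, and C2 cannot be eroded by the basic ylide because it is already in its thermodynamic configuration.

Step 13
Reactants: 23 triethylsilyl ether of the target
Product: 24 CNP0213097.1
Conditions: Bu4NF, AcOH, THF, 0 °C to rt
Reagents that add atoms: none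
Why: Fluoride cleaves the triethylsilyl ether (desilylation), and the acetic acid buffer keeps the liberated cis-bromohydrin from base-induced ring contraction while the epoxide stays intact.

**Compound list**

1 | (1S,2S,4R)-1-methyl-4-(prop-1-en-2-yl)cyclohexane-1,2-diol (limonene-1,2-diol) | C=C(C)[C@@H]1CC[C@](C)(O)[C@@H](O)C1 | starting material
2 | cyclic sulfite of 1 (both configurations at sulfur) | C=C(C)[C@@H]1CC[C@]2(C)OS(=O)O[C@H]2C1 | intermediate (not isolated)
3 | cyclic sulfate of (1S,2S,4R)-4-acetyl-1-methylcyclohexane-1,2-diol | CC(=O)[C@@H]1CC[C@]2(C)OS(=O)(=O)O[C@H]2C1 | intermediate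
4 | lithium (1S,2R,4R)-4-acetyl-2-bromo-1-methylcyclohexyl sulfate | CC(=O)[C@@H]1CC[C@](C)(OS(=O)(=O)[O-])[C@H](Br)C1.[Li+] | intermediate (not isolated)
5 | 1-[(1R,3R,4S)-3-bromo-4-hydroxy-4-methylcyclohexyl]ethan-1-one | CC(=O)[C@@H]1CC[C@](C)(O)[C@H](Br)C1 | intermediate
6 | 1-[(1R,3R,4S)-3-bromo-4-methyl-4-(triethylsilyloxy)cyclohexyl]ethan-1-one | CC(=O)[C@@H]1CC[C@](C)(O[Si](CC)(CC)CC)[C@H](Br)C1 | intermediate
7 | 1-[(1R,3R,4S)-3-bromo-4-methyl-4-(triethylsilyloxy)cyclohexyl]ethenyl trifluoromethanesulfonate | C=C(OS(=O)(=O)C(F)(F)F)[C@@H]1CC[C@](C)(O[Si](CC)(CC)CC)[C@H](Br)C1 | intermediate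
8 | (3-ethoxy-3-oxopropyl)zinc bromide | CCOC(=O)CC[Zn]Br | starting material
9 | ethyl 4-[(1R,3R,4S)-3-bromo-4-methyl-4-(triethylsilyloxy)cyclohexyl]pent-4-enoate | CCOC(=O)CCC(=C)[C@@H]1CC[C@](C)(O[Si](CC)(CC)CC)[C@H](Br)C1 | intermediate
10 | 4-[(1R,3R,4S)-3-bromo-4-methyl-4-(triethylsilyloxy)cyclohexyl]pent-4-enal | O=CCCC(=C)[C@@H]1CC[C@](C)(O[Si](CC)(CC)CC)[C@H](Br)C1 | intermediate
11 | 2-chloro-4-[(1R,3R,4S)-3-bromo-4-methyl-4-(triethylsilyloxy)cyclohexyl]pent-4-enal (both C2 epimers) | O=CC(Cl)CC(=C)[C@@H]1CC[C@](C)(O[Si](CC)(CC)CC)[C@H](Br)C1 | intermediate (not isolated)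
12 | 2-chloro-4-[(1R,3R,4S)-3-bromo-4-methyl-4-(triethylsilyloxy)cyclohexyl]pent-4-en-1-ol (both C2 epimers) | OCC(Cl)CC(=C)[C@@H]1CC[C@](C)(O[Si](CC)(CC)CC)[C@H](Br)C1 | intermediate
13 | (1R,4R,5R)-4,7,7-trimethyl-6-thiabicyclo[3.2.1]octane (isothiocineole) | C[C@@H]1CC[C@@H]2C[C@H]1SC2(C)C | starting material
14 | 2-chloro-4-[(1R,3R,4S)-3-bromo-4-methyl-4-(triethylsilyloxy)cyclohexyl]pent-4-en-1-yl trifluoromethanesulfonate | O=S(=O)(OCC(Cl)CC(=C)[C@@H]1CC[C@](C)(O[Si](CC)(CC)CC)[C@H](Br)C1)C(F)(F)F | intermediate (not isolated)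
15 | S-{2-chloro-4-[(1R,3R,4S)-3-bromo-4-methyl-4-(triethylsilyloxy)cyclohexyl]pent-4-en-1-yl}isothiocineolium triflate (alkyl group on the exo face of sulfur; both C–Cl epimers) | ClC(C[S@+]1C(C)(C)[C@@H]2CC[C@@H](C)[C@H]1C2)CC(=C)[C@@H]1CC[C@](C)(O[Si](CC)(CC)CC)[C@H](Br)C1.[O-]S(=O)(=O)C(F)(F)F | intermediate
16 | pentane-2,4-dione | CC(=O)CC(C)=O | starting material
17 | but-3-en-2-one | C=CC(C)=O | starting material
18 | 3-acetylheptane-2,6-dione | CC(=O)CCC(C(C)=O)C(C)=O | intermediate
19 | S-{(1E)-4-[(1R,3R,4S)-3-bromo-4-methyl-4-(triethylsilyloxy)cyclohexyl]penta-1,4-dien-1-yl}isothiocineolium triflate | C=C(C/C=C/[S@+]1C(C)(C)[C@@H]2CC[C@@H](C)[C@H]1C2)[C@@H]1CC[C@](C)(O[Si](CC)(CC)CC)[C@H](Br)C1.[O-]S(=O)(=O)C(F)(F)F | intermediate (not isolated)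
20 | sulfonium ylide from addition of the enolate of 18 to C1 of 19 (ylide carbon is C3; both C1 epimers, interconverting) | CC(=O)CCC(C(C)=O)(C(C)=O)C(CC(=C)[C@@H]1CC[C@](C)(O[Si](CC)(CC)CC)[C@H](Br)C1)[CH-][S@+]1C(C)(C)[C@@H]2CC[C@@H](C)[C@H]1C2 | intermediate (not isolated)
21 | 1,1'-[(1R,2R,6S)-2-{2-[(1R,3R,4S)-3-bromo-4-methyl-4-(triethylsilyloxy)cyclohexyl]prop-2-en-1-yl}-6-methyl-7-oxabicyclo[4.1.0]heptane-3,3-diyl]di(ethan-1-one) (ring A: C1 R, C3 R, C4 S) | C=C(C[C@@H]1C(C(C)=O)(C(C)=O)CC[C@]2(C)O[C@H]12)[C@@H]1CC[C@](C)(O[Si](CC)(CC)CC)[C@H](Br)C1 | intermediate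
22 | 1-[(1R,2R,3S,6S)-2-{2-[(1R,3R,4S)-3-bromo-4-methyl-4-(triethylsilyloxy)cyclohexyl]prop-2-en-1-yl}-6-methyl-7-oxabicyclo[4.1.0]heptan-3-yl]ethan-1-one | C=C(C[C@@H]1[C@@H](C(C)=O)CC[C@]2(C)O[C@H]12)[C@@H]1CC[C@](C)(O[Si](CC)(CC)CC)[C@H](Br)C1 | intermediate
23 | triethyl{[(1S,2R,4R)-2-bromo-1-methyl-4-{3-[(1R,2R,3S,6S)-6-methyl-3-(prop-1-en-2-yl)-7-oxabicyclo[4.1.0]heptan-2-yl]prop-1-en-2-yl}cyclohexyl]oxy}silane | C=C(C[C@@H]1[C@@H](C(=C)C)CC[C@]2(C)O[C@H]12)[C@@H]1CC[C@](C)(O[Si](CC)(CC)CC)[C@H](Br)C1 | intermediate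
24 | (1S,2R,4R)-2-bromo-1-methyl-4-{3-[(1R,2R,3S,6S)-6-methyl-3-(prop-1-en-2-yl)-7-oxabicyclo[4.1.0]heptan-2-yl]prop-1-en-2-yl}cyclohexan-1-ol (CNP0213097.1) | C=C(C[C@@H]1[C@@H](C(=C)C)CC[C@]2(C)O[C@H]12)[C@@H]1CC[C@](C)(O)[C@H](Br)C1 | target

**Step count.** Total: 13 steps. Longest linear sequence: 12 steps (steps 1 to 8 and 10 to 13); step 9 is a one-step side branch.

**Steps most likely to fail**

Step 10 (key step). The conjugate addition of the hindered tertiary diketonate to the beta-substituted alkenylsulfonium salt may be slow, so that ylide decomposition competes. Facial control by the sulfide, or the cis placement of the epoxide and the C1 side chain, may also be incomplete. The fallback is the phosphorus analogue, which separates ring construction from oxygen transfer. It sets out from 12 and 18. Chlorohydrin 12 is converted through its triflate with PPh3 into the (2-chloroalkyl)triphenylphosphonium triflate F1. F1 and 18 with DBU should give, by HCl elimination, Michael addition and intramolecular Wittig reaction, the cyclohexene F2; C1–C2 and C3=C4 are again formed in one operation. Shi epoxidation of the trisubstituted ring alkene, with the fructose-derived ketone of the enantiomeric series that delivers oxygen to the required face, then leads to 21. This variant gives up reagent control at C1, so 21 has to be separated from its ring A diastereomers. The route is rejoined at 21 and continues with step 11.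

Step 8. Alkylation of the hindered sulfide by the beta-branched, beta-chloro triflate may lose out to elimination or decomposition of the triflate. The fallback sets out from 12 and makes the C–S bond by epoxide opening instead. K2CO3 in MeOH closes 12 to the terminal epoxide F3. Opening of F3 at its terminal carbon by 13 with CF3SO3H (CH2Cl2, −78 °C) gives the beta-hydroxy sulfonium triflate F4. Mesylation (Ms2O, pyridine) gives the beta-mesyloxy sulfonium triflate F5. F5 replaces 15 in step 10, where DBU eliminates methanesulfonic acid, and the route is rejoined at 19.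

Step 5. Transmetalation to the hindered 1,1-disubstituted alkenylpalladium intermediate may be slow, so that protonation of the functionalised alkylzinc reagent and reduction of the triflate compete. The fallback sets out from 6 and builds the chain by a sigmatropic route. Wittig methylenation (Ph3PCH3Br, KOtBu) gives the isopropenyl compound F6. SeO2-catalysed allylic oxidation with t-BuOOH gives the allylic alcohol F7. Hg(OAc)2-catalysed exchange with ethyl vinyl ether gives the allyl vinyl ether F8, which on heating (toluene, 140 °C) undergoes Claisen rearrangement. The route is rejoined at 10, so that steps 4 to 6 are bypassed.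

Further compounds
F1 | step 10 | {2-chloro-4-[(1R,3R,4S)-3-bromo-4-methyl-4-(triethylsilyloxy)cyclohexyl]pent-4-en-1-yl}triphenylphosphonium triflate (both C–Cl epimers) | ClC(C[P+](c1ccccc1)(c1ccccc1)c1ccccc1)CC(=C)[C@@H]1CC[C@](C)(O[Si](CC)(CC)CC)[C@H](Br)C1.[O-]S(=O)(=O)C(F)(F)F
F2 | step 10 | 1,1'-[2-{2-[(1R,3R,4S)-3-bromo-4-methyl-4-(triethylsilyloxy)cyclohexyl]prop-2-en-1-yl}-4-methylcyclohex-3-ene-1,1-diyl]di(ethan-1-one) (both epimers at the ring A stereocentre) | C=C(CC1C=C(C)CCC1(C(C)=O)C(C)=O)[C@@H]1CC[C@](C)(O[Si](CC)(CC)CC)[C@H](Br)C1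
F3 | step 8 | 2-{2-[(1R,3R,4S)-3-bromo-4-methyl-4-(triethylsilyloxy)cyclohexyl]prop-2-en-1-yl}oxirane (both epoxide epimers) | C=C(CC1CO1)[C@@H]1CC[C@](C)(O[Si](CC)(CC)CC)[C@H](Br)C1
F4 | step 8 | S-{2-hydroxy-4-[(1R,3R,4S)-3-bromo-4-methyl-4-(triethylsilyloxy)cyclohexyl]pent-4-en-1-yl}isothiocineolium triflate | OC(C[S@+]1C(C)(C)[C@@H]2CC[C@@H](C)[C@H]1C2)CC(=C)[C@@H]1CC[C@](C)(O[Si](CC)(CC)CC)[C@H](Br)C1.[O-]S(=O)(=O)C(F)(F)F
F5 | step 8 | S-{2-(methanesulfonyloxy)-4-[(1R,3R,4S)-3-bromo-4-methyl-4-(triethylsilyloxy)cyclohexyl]pent-4-en-1-yl}isothiocineolium triflate | CS(=O)(=O)OC(C[S@+]1C(C)(C)[C@@H]2CC[C@@H](C)[C@H]1C2)CC(=C)[C@@H]1CC[C@](C)(O[Si](CC)(CC)CC)[C@H](Br)C1.[O-]S(=O)(=O)C(F)(F)F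
F6 | step 5 | {[(1S,2R,4R)-2-bromo-1-methyl-4-(prop-1-en-2-yl)cyclohexyl]oxy}triethylsilane | C=C(C)[C@@H]1CC[C@](C)(O[Si](CC)(CC)CC)[C@H](Br)C1
F7 | step 5 | 2-[(1R,3R,4S)-3-bromo-4-methyl-4-(triethylsilyloxy)cyclohexyl]prop-2-en-1-ol | C=C(CO)[C@@H]1CC[C@](C)(O[Si](CC)(CC)CC)[C@H](Br)C1
F8 | step 5 | {[(1S,2R,4R)-2-bromo-4-[3-(ethenyloxy)prop-1-en-2-yl]-1-methylcyclohexyl]oxy}triethylsilane | C=COCC(=C)[C@@H]1CC[C@](C)(O[Si](CC)(CC)CC)[C@H](Br)C1
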